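## The problem

Echinoclathrine A (13) is an achiral biaryl whose benzene ring carries the decanamide nitrogen on C1, a free hydroxyl on C2 and a 2-methylpyridin-4-yl ring on C6. There is no stereocentre and the biaryl axis rotates freely, so the difficulty is purely regiochemical: three different substituents on three contiguous carbons, with nitrogen in the middle. The ten-carbon chain is attached only through the amide and can be brought in late as one piece. The o-amidophenol is the delicate part: it is easily oxidised, it closes to a benzoxazole under dehydrating acid, and its acyl group can move between N and O. The pyridine nitrogen is basic, binds metals and can be alkylated. The feature that invites a ring synthesis is that the oxygen on C2 and the nitrogen on C1 are neighbours and can both be bonded to one carbonyl carbon, the carbon that ends as the amide carbonyl. Such a carbamate is a three-atom tether between a 3-oxy-2-pyrone (C2 to C5 of the benzene ring) and a nitrogen-bound pyridylalkyne (C1 and C6), and it lets the two meet in one orientation only.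

## Retrosynthesis

**13 from 12 (N–CH2 bond of a 4-methoxybenzyl group).** Nitrogen needs a third substituent throughout the ynamide stage, because an N–H ynamide would tautomerise. The 4-methoxybenzyl group arrives with isocyanate 6, should survive copper, heat and a Grignard reagent, and leaves an anilide under acid. Allyl was rejected because N-allyl ynamides rearrange on heating, and plain benzyl because it is hard to remove from an amide. Precursor 12 differs from 13 only by this group. The forward reaction must cleave the benzyl group without letting the acyl group leave nitrogen for good.

**12 from 10 and 11 (amide C(=O)–C9 bond cut, carbonyl carbon rejoined to the phenol oxygen).** This leads back to the cyclic carbamate 10 and nonylmagnesium bromide 11. The neighbouring option, hydrolysing the carbamate and acylating the aminophenol, discards the tether carbon and costs three operations. Here the carbonyl is kept and the phenol is set free in the same step. The forward reaction must stop after one addition: the aryloxide has to leave the tetrahedral intermediate, and the hindered tertiary amide has to resist a second equivalent.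

**10 from 8 (benzene bonds C1–C2 and C5–C6 cut, a one-carbon lactone bridge returned across C2 and C5).** This is the disconnection the plan rests on. The obvious neighbour, cutting the biaryl bond, merely buys a 1,2,3-trisubstituted arene, whereas this cut builds the pattern. An untethered union of a pyrone and an ynamide was not considered further because its orientation is uncertain. Precursor 8 has no benzene ring and is two flat pieces joined by a carbamate. The forward reaction needs the carbamate to reach the rotamer that holds pyrone and alkyne on the same side, and needs the ynamide to survive the temperature required.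

**8 from 7 and 4 (N–C(sp) bond).** Making the carbamate C–O bond last would need an N-alkynyl carbamoyl halide, a reagent class with no secure standing. Alkynylating the N–H carbamate 7 with bromoalkyne 4 is the standard ynamide construction. It must work on a base-sensitive aryl carbamate, and at a temperature below that of the cycloaddition so that 8 can be isolated.

**7 from 5 and 6 (carbamate C(=O)–O bond).** Addition of 3-hydroxy-2H-pyran-2-one 5 to 4-methoxybenzyl isocyanate 6 forms the bond without any by-product and places the protecting group and the future amide carbon in one operation.

**4 from 3, and 3 from 1 and 2 (C–Br, then C(sp2)–C(sp)).** Bromoalkyne 4 comes from silylalkyne 3 by bromodesilylation, and 3 from 4-bromo-2-methylpyridine 1 and ethynyltrimethylsilane 2 by Sonogashira coupling. The pyridine ring is bought complete and only its C4 substituent is changed.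

## Roads not taken

**Alternative 1:** This road cuts no carbon–carbon bond of the benzene ring. It disconnects C1–N and C2–O and removes the aromaticity, leading back to the ketone A1, 2-(2-methylpyridin-4-yl)cyclohexan-1-one, and the amine A2, decan-1-amine. In the forward step A1 condenses with A2 while the nitroxyl A3 (TEMPO) oxygenates the α-methylene and dehydrogenates the ring to the aminophenol A4, 2-(decylamino)-3-(2-methylpyridin-4-yl)phenol.

- Merits: it is short, needs no protecting group, and the 1,2,3-pattern follows from the ketone carbon of A1 and its two α-carbons.
- Weak points: the two α-positions of A1 differ, and oxygenation at the aryl-bearing one would stop aromatisation. A4 is also at the amine oxidation level, not the amide level. An amide cannot serve as the condensing nitrogen, so the N–CH2 group of A4 must be oxidised next to an electron-rich aminophenol. That would most plausibly run through the benzoxazole A12, 4-(2-methylpyridin-4-yl)-2-nonyl-1,3-benzoxazole, and a hydrolysis.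
- Comparison: even with those two extra steps this road is shorter than the chosen one, and its key reaction type is established on simple ketones. The chosen plan sets against it an unambiguous regiochemistry and a nitrogen that is at the acyl oxidation level from the start.

**Alternative 2:** This road cuts the pyridine ring at its own C3–C4, N1–C2 and N1–C6 bonds (Kröhnke pyridine synthesis). The ylide of the pyridinium salt A5, 1-(2-oxopropyl)pyridin-1-ium chloride, adds to the β-carbon of the enal A6, (E)-3-(3-methoxy-2-nitrophenyl)prop-2-enal. The ammonium salt A7, ammonium acetate, supplies the ring nitrogen, and loss of the pyridinium leaving group gives the biaryl A8, 4-(3-methoxy-2-nitrophenyl)-2-methylpyridine.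

- Merits: it is a robust named reaction, the 1,2,3-pattern is bought with the nitroarene of A6, and every step after A8 is routine.
- Weak points: it builds the ring that the chosen plan buys as 1. The enal A6 is a less reliable acceptor for the ylide of A5 than an enone would be, and its ortho-nitro group crowds the β-carbon. After A8 a nitro reduction, an acylation and a methyl ether cleavage remain.
- Comparison: this road is about five steps of known chemistry and is more certain than the chosen plan, and at least as short. The chosen plan sets against it that it constructs the ring where the real difficulty lies, carries the amide carbon from the outset, needs no redox or ether adjustments, and lets either the acyl chain or the C6 aryl group be varied by changing one reagent.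

**Alternative 3:** This road cuts the pyridine ring at its own C2–C3 and C4–C5 bonds. The enamine formed in the flask from the ketone A9, 1-(2-nonyl-1,3-benzoxazol-4-yl)ethan-1-one, and pyrrolidine A10 adds across C3 and C6 of the triazine A11, 3-methyl-1,2,4-triazine. Extrusion of the N1–N2 unit of A11 and elimination of A10 give the benzoxazole A12, 4-(2-methylpyridin-4-yl)-2-nonyl-1,3-benzoxazole, and one hydrolytic ring opening would finish the synthesis.

- Merits: the benzoxazole of A9 protects O and N and already holds the chain, and the reaction type is established.
- Weak points: A11 has no activating group and is a reluctant diene. Aryl methyl ketone enamines form slowly, and the one from A9 is flanked by the oxazole nitrogen. The required orientation puts the new bond at the methyl-bearing C3 of A11, so the regiochemistry is not assured. A9 itself needs a 1,2,3-trisubstituted benzene, so the pattern problem is only moved back, and again a purchasable ring is built.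
- Comparison: length is similar and precedent for the reaction class is stronger than for the chosen key step. The chosen plan has in its favour that its regiochemistry is enforced by a tether and not by substituent effects.

Key step: step 5

Assumption: 3-hydroxy-2H-pyran-2-one (5) is taken as a purchased compound; the 4-methoxybenzyl group is kept as the nitrogen substituent from step 3 to step 7.

## Route

**Step 1**
Reactants: 1 4-bromo-2-methylpyridine; 2 ethynyltrimethylsilane
Product: 3 2-methyl-4-[(trimethylsilyl)ethynyl]pyridine
Conditions: PdCl2(PPh3)2 (2 mol%), CuI (4 mol%), Et3N, THF, 50 °C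
Reagents that add atoms: none
Why: Sonogashira coupling; the C4–Br bond of the electron-poor pyridine adds readily to zerovalent palladium, and the silyl group prevents double coupling.

**Step 2**
Reactants: 3 2-methyl-4-[(trimethylsilyl)ethynyl]pyridine
Product: 4 4-(bromoethynyl)-2-methylpyridine
Conditions: NBS (1.2 equiv), AgNO3 (0.3 equiv), acetone, rt, dark
Reagents that add atoms: N-bromosuccinimide, O=C1CCC(=O)N1Br
Why: Silver-catalysed bromodesilylation; AgNO3 exchanges the alkynyl C–Si bond for C–Ag and the silver acetylide is brominated by N-bromosuccinimide. Ring and methyl C–H bonds should be untouched at room temperature in the dark, and 4 is to be used promptly.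

**Step 3**
Reactants: 5 3-hydroxy-2H-pyran-2-one; 6 4-methoxybenzyl isocyanate
Product: 7 2-oxo-2H-pyran-3-yl N-(4-methoxybenzyl)carbamate
Conditions: Et3N (0.1 equiv), CH2Cl2, 0 °C to rt
Reagents that add atoms: none
Why: Amine-catalysed addition of an acidic enol O–H to an isocyanate (carbamoylation); the reaction is an addition with no by-product, and the mild catalyst should leave the pyrone lactone intact.

**Step 4**
Reactants: 7 2-oxo-2H-pyran-3-yl N-(4-methoxybenzyl)carbamate; 4 4-(bromoethynyl)-2-methylpyridine
Product: 8 2-oxo-2H-pyran-3-yl N-(4-methoxybenzyl)-N-[(2-methylpyridin-4-yl)ethynyl]carbamate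
Conditions: CuSO4·5H2O (10 mol%), 1,10-phenanthroline (20 mol%), K3PO4 (2 equiv), PhMe, 60–65 °C
Reagents that add atoms: none
Why: Copper-catalysed N-alkynylation of a carbamate with a 1-bromoalkyne (Ullmann-type amidation at an sp carbon) via a copper amidate. Phenanthroline should outcompete the pyridine for copper, ligand and base are non-nucleophilic toward the pyrone, and the temperature is kept below that expected for the cycloaddition.

**Step 5**
Reactants: 8 2-oxo-2H-pyran-3-yl N-(4-methoxybenzyl)-N-[(2-methylpyridin-4-yl)ethynyl]carbamate
Product: 10 3-(4-methoxybenzyl)-4-(2-methylpyridin-4-yl)-1,3-benzoxazol-2(3H)-one, via bridged bicyclic lactone 9 (not isolated)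
Conditions: PhMe (0.02 M), BHT (0.1 equiv), sealed tube, 150 °C
Reagents that add atoms: none
Why: Proposed new method: on heating, rotation about the carbamate C–O and C–N bonds brings the alkyne over the pyrone, whose C3=C4–C5=C6 diene adds to it in a type 1 intramolecular [4+2] cycloaddition that forms the C3–Cα and C6–Cβ bonds and gives bridged lactone 9; 9 then loses CO2 by retro-[4+2], which is irreversible and leaves the benzene ring of 10. The closest known reaction types are the intramolecular Diels–Alder reaction of alkyne-tethered 2-pyrones with CO2 extrusion and the intramolecular [4+2] cycloaddition of ynamides that carry the diene on a three-atom tether through nitrogen; an O–C(=O)–N tether joining the two has not been used. The benzene ring is closed by the cycloaddition–cycloreversion pair, and the five-membered oxazolone ring is the tether ring, closed by the C3–Cα bond in a 5-exo-dig sense with respect to the alkyne. No stereocentre remains, since the two bridgehead centres of racemic 9 are erased when CO2 leaves. The selectivity needed is regiochemical and the tether secures it, because three atoms can only span pyrone C3 and the nitrogen-bearing alkyne carbon; this orientation should also be the polarity-matched one, the nucleophilic C3 terminus of the pyrone meeting the electrophilic α-carbon of the ynamide. Dilution is meant to suppress bimolecular addition, BHT radical polymerisation, and dry neutral toluene hydration of the ynamide.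

**Step 6**
Reactants: 10 3-(4-methoxybenzyl)-4-(2-methylpyridin-4-yl)-1,3-benzoxazol-2(3H)-one; 11 nonylmagnesium bromide
Product: 12 N-[2-hydroxy-6-(2-methylpyridin-4-yl)phenyl]-N-(4-methoxybenzyl)decanamide
Conditions: 11 (1.3 equiv), THF, −40 to 0 °C; aq NH4Cl
Reagents that add atoms: none
Why: Grignard addition to the carbonyl of a cyclic N-substituted carbamate with ring opening to a tertiary amide; the tetrahedral intermediate should expel the aryloxide, the better leaving group. The resulting amide, flanked by a 2,6-disubstituted aryl group and a benzyl group and sitting next to a magnesium phenoxide, should resist a second addition at low temperature.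

**Step 7**
Reactants: 12 N-[2-hydroxy-6-(2-methylpyridin-4-yl)phenyl]-N-(4-methoxybenzyl)decanamide
Product: 13 echinoclathrine A, N-[2-hydroxy-6-(2-methylpyridin-4-yl)phenyl]decanamide
Conditions: TFA, anisole (5 equiv), 70 °C; then aq NaHCO3
Reagents that add atoms: none
Why: Acidolytic N-debenzylation; the O-protonated anilide loses the stabilised 4-methoxybenzyl cation, which anisole traps by Friedel–Crafts alkylation. Any acyl group that has moved to the phenol oxygen under acid should return to nitrogen by O-to-N acyl transfer on neutralisation.

## Compound list

1 | 4-bromo-2-methylpyridine | Cc1cc(Br)ccn1 | starting material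
2 | ethynyltrimethylsilane | C#C[Si](C)(C)C | starting material
3 | 2-methyl-4-[(trimethylsilyl)ethynyl]pyridine | Cc1cc(C#C[Si](C)(C)C)ccn1 | intermediate
4 | 4-(bromoethynyl)-2-methylpyridine | Cc1cc(C#CBr)ccn1 | intermediate
5 | 3-hydroxy-2H-pyran-2-one | O=C1OC=CC=C1O | starting material
6 | 4-methoxybenzyl isocyanate | COc1ccc(CN=C=O)cc1 | starting material
7 | 2-oxo-2H-pyran-3-yl N-(4-methoxybenzyl)carbamate | COc1ccc(CNC(=O)OC2=CC=COC2=O)cc1 | intermediate
8 | 2-oxo-2H-pyran-3-yl N-(4-methoxybenzyl)-N-[(2-methylpyridin-4-yl)ethynyl]carbamate | COc1ccc(CN(C#Cc2ccnc(C)c2)C(=O)OC2=CC=COC2=O)cc1 | intermediate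
9 | bridged bicyclic lactone: 2-oxabicyclo[2.2.2]octa-5,7-dien-3-one with the N-(4-methoxybenzyl)oxazolone ring fused across bridgehead C4 and alkene carbon C8, and 2-methylpyridin-4-yl on C7 (racemic, relative configuration fixed by the bicycle) | O=C1OC2C=CC13OC(=O)N(Cc4ccc(OC)cc4)C3=C2c2ccnc(C)c2 | intermediate (not isolated)
10 | 3-(4-methoxybenzyl)-4-(2-methylpyridin-4-yl)-1,3-benzoxazol-2(3H)-one | COc1ccc(CN2C(=O)Oc3cccc(-c4ccnc(C)c4)c32)cc1 | intermediate
11 | nonylmagnesium bromide | CCCCCCCCC[Mg]Br | starting material
12 | N-[2-hydroxy-6-(2-methylpyridin-4-yl)phenyl]-N-(4-methoxybenzyl)decanamide | CCCCCCCCCC(=O)N(Cc1ccc(OC)cc1)c1c(O)cccc1-c1ccnc(C)c1 | intermediate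
13 | echinoclathrine A, N-[2-hydroxy-6-(2-methylpyridin-4-yl)phenyl]decanamide | CCCCCCCCCC(=O)Nc1c(O)cccc1-c1ccnc(C)c1 | target

## Step count and risks

Total: 7 steps. Longest linear sequence: 6 steps (1 → 3 → 4 → 8 → 10 → 12 → 13); step 3 is a one-step branch.

**Step 5 (key step, proposed new method).** The most likely failure is that the cycloaddition does not outrun thermal loss of the ynamide. The carbamate must leave its preferred rotamer and bend a short, fully conjugated tether, so the temperature required may be high enough for migration of the benzyl group from nitrogen to carbon, hydration, or oligomerisation. The fallback uses known chemistry, sets out from 1 and comes back to the route at 10. Miyaura borylation of 1 (B2pin2, Pd(dppf)Cl2, KOAc, dioxane) should give 2-methyl-4-(4,4,5,5-tetramethyl-1,3,2-dioxaborolan-2-yl)pyridine F1. Purchased 2-amino-3-bromophenol F2 would be closed with carbonyldiimidazole to 4-bromo-1,3-benzoxazol-2(3H)-one F3. N-Alkylation with 4-methoxybenzyl chloride and K2CO3 would then give 4-bromo-3-(4-methoxybenzyl)-1,3-benzoxazol-2(3H)-one F4. Suzuki–Miyaura coupling of F4 with F1 (Pd(OAc)2, SPhos, K3PO4, toluene/water) would give 10.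

**Step 4.** The most likely failure is base-induced fragmentation of the secondary aryl carbamate. Deprotonation at nitrogen followed by E1cB loss of the pyranolate gives the isocyanate, which is lost for good if water intercepts it. Homocoupling or self-quaternisation of the pyridyl bromoalkyne is a second concern. The fallback sets out from 3 (with 7) and comes back at 8. K2CO3 in methanol would remove the silyl group to give 4-ethynyl-2-methylpyridine F5. CuI in aqueous ammonia and ethanol would convert it into [(2-methylpyridin-4-yl)ethynyl]copper F6. Oxidative coupling of F6 with 7 under O2 with TMEDA in MeCN at room temperature would give 8. This uses neither a bromoalkyne nor a hot inorganic base.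

**Step 6.** The most likely failure is a second addition of the Grignard reagent to the new amide, giving ketone and cleaved aminophenol, or incomplete addition if the reagent is held back to avoid this. The fallback sets out from 10 and comes back at 13. Hot TFA with anisole would remove the benzyl group to give 4-(2-methylpyridin-4-yl)-1,3-benzoxazol-2(3H)-one F7. Aqueous NaOH in ethanol at reflux would open the carbamate to 2-amino-3-(2-methylpyridin-4-yl)phenol F8. Selective N-acylation of F8 with decanoyl chloride (NaHCO3, THF/water) would give 13.

**Step 7.** The most likely failure is acid-promoted migration of the acyl group to the phenol oxygen followed by cyclodehydration toward a benzoxazolium species, or benzylation of the electron-rich phenol ring by the released cation. The fallback sets out from 12 and comes back at 13. Acetylation (Ac2O, pyridine) would mask the phenol as 2-[N-(4-methoxybenzyl)decanamido]-3-(2-methylpyridin-4-yl)phenyl acetate F9. Oxidative debenzylation with (NH4)2Ce(NO3)6 in MeCN/water would give 2-(decanoylamino)-3-(2-methylpyridin-4-yl)phenyl acetate F10. K2CO3 in methanol would then remove the acetate of F10 to give 13.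

## Further compounds

F1 | step 5 | 2-methyl-4-(4,4,5,5-tetramethyl-1,3,2-dioxaborolan-2-yl)pyridine | Cc1cc(B2OC(C)(C)C(C)(C)O2)ccn1
F2 | step 5 | 2-amino-3-bromophenol | Nc1c(O)cccc1Br
F3 | step 5 | 4-bromo-1,3-benzoxazol-2(3H)-one | O=C1Nc2c(Br)cccc2O1
F4 | step 5 | 4-bromo-3-(4-methoxybenzyl)-1,3-benzoxazol-2(3H)-one | COc1ccc(CN2C(=O)Oc3cccc(Br)c32)cc1
F5 | step 4 | 4-ethynyl-2-methylpyridine | Cc1cc(C#C)ccn1
F6 | step 4 | [(2-methylpyridin-4-yl)ethynyl]copper | Cc1cc(C#C[Cu])ccn1
F7 | step 6 | 4-(2-methylpyridin-4-yl)-1,3-benzoxazol-2(3H)-one | O=C1Nc2c(-c3ccnc(C)c3)cccc2O1
F8 | step 6 | 2-amino-3-(2-methylpyridin-4-yl)phenol | Nc1c(O)cccc1-c1ccnc(C)c1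
F9 | step 7 | 2-[N-(4-methoxybenzyl)decanamido]-3-(2-methylpyridin-4-yl)phenyl acetate | CCCCCCCCCC(=O)N(Cc1ccc(OC)cc1)c1c(OC(C)=O)cccc1-c1ccnc(C)c1
F10 | step 7 | 2-(decanoylamino)-3-(2-methylpyridin-4-yl)phenyl acetate | CCCCCCCCCC(=O)Nc1c(OC(C)=O)cccc1-c1ccnc(C)c1
A1 | alternative 1 | 2-(2-methylpyridin-4-yl)cyclohexan-1-one (racemic) | Cc1cc(C2CCCCC2=O)ccn1
A2 | alternative 1 | decan-1-amine | CCCCCCCCCCN
A3 | alternative 1 | 2,2,6,6-tetramethylpiperidin-1-oxyl (TEMPO) | CC1(C)CCCC(C)(C)N1[O]
A4 | alternative 1 | 2-(decylamino)-3-(2-methylpyridin-4-yl)phenol | CCCCCCCCCCNc1c(O)cccc1-c1ccnc(C)c1
A5 | alternative 2 | 1-(2-oxopropyl)pyridin-1-ium chloride | CC(=O)C[n+]1ccccc1.[Cl-]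
A6 | alternative 2 | (E)-3-(3-methoxy-2-nitrophenyl)prop-2-enal | COc1cccc(/C=C/C=O)c1[N+](=O)[O-]
A7 | alternative 2 | ammonium acetate | CC(=O)[O-].[NH4+]
A8 | alternative 2 | 4-(3-methoxy-2-nitrophenyl)-2-methylpyridine | COc1cccc(-c2ccnc(C)c2)c1[N+](=O)[O-]
A9 | alternative 3 | 1-(2-nonyl-1,3-benzoxazol-4-yl)ethan-1-one | CCCCCCCCCc1nc2c(C(C)=O)cccc2o1
A10 | alternative 3 | pyrrolidine | C1CCNC1
A11 | alternative 3 | 3-methyl-1,2,4-triazine | Cc1nccnn1
A12 | alternative 3 | 4-(2-methylpyridin-4-yl)-2-nonyl-1,3-benzoxazole | CCCCCCCCCc1nc2c(-c3ccnc(C)c3)cccc2o1
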